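**Retrosynthetic overview**

1. The target is read with cembrane numbering: C1 carries the 2-acetoxypropan-2-yl group (carbinol carbon C15), then C2, Z-C3=C4, C5, C6, oxirane C7–C8, C9, C10–OAc, E-C11=C12, C13, C14. It has one 14-membered carbocycle fused to one oxirane, and the last operation is diimide saturation of a C5=C6 alkene.
2. Key disconnection: ring-closing metathesis that makes C5=C6. The enabling feature is that the C5–C6 ethano link is the only ring bond lying between the trisubstituted C3=C4 alkene and the C7–C8 oxirane. Raised to the alkene level it splits into a vinyl-diene end (C3=C4–C5=CH2) and a vinyl-oxirane end (CH2=C6–C7). These are the only monosubstituted alkenes of a fully functionalised acyclic diacetate, and the ring alkene they leave is the only disubstituted one.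
3. Acyclic chain: the vinyl oxirane comes from Sharpless epoxidation, oxidation and methylenation of an E-allylic alcohol. C6–C9 and the C10 carbinol come from a catalytic asymmetric vinylogous Mukaiyama aldol on an E-enal (C10–C12), itself made by zirconium-catalysed carboalumination of a terminal alkyne.
4. C1 and the Z-C3=C4 unit come from Evans alkylation of a hex-5-ynoyl oxazolidinone with (Z)-1-bromo-3-iodobut-2-ene; the ester becomes the CMe2O carbinol and Stille vinylation gives the diene.
5. Ring order: the oxirane first (step 15), the 14-membered carbocycle second (step 20).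

Key step: step 20

Remark: the target SMILES is read as (1R,3Z,7R,8R,10R,11E) in the numbering above, with a trans oxirane (C6 and C9 on opposite faces); these locants are used in all names below.
Remark: the ketene acetal geometry of 21 is left undefined in its SMILES because it does not affect the product, and the antipode of the bisphosphoramide catalyst in step 12 is the one that directs Re-face attack on the aldehyde.

**Route**

Step 1
Reactants: 1 but-2-yn-1-ol
Product: 3 (Z)-3-iodobut-2-en-1-ol, via cyclic vinylalanate 2 (not isolated)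
Conditions: NaAlH2(OCH2CH2OMe)2, THF, 0 °C → rt; then I2, −78 → 0 °C
Reagents that add atoms: iodine, II
Why: Hydroxyl-directed trans-hydroalumination of the propargylic alcohol places aluminium on C3 cis to the CH2O group inside a five-membered alanate, and iodinolysis with retention should give the Z-iodide as one isomer.

Step 2
Reactants: 3 (Z)-3-iodobut-2-en-1-ol
Product: 4 (Z)-1-bromo-3-iodobut-2-ene
Conditions: CBr4, PPh3, CH2Cl2, 0 °C
Reagents that add atoms: carbon tetrabromide, BrC(Br)(Br)Br
Why: Appel bromination converts the primary allylic alcohol into the bromide under neutral conditions, which should avoid allylic transposition and Z/E isomerisation.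

Step 3
Reactants: 5 hex-5-ynoic acid; 6 (S)-4-benzyl-1,3-oxazolidin-2-one
Product: 8 (S)-4-benzyl-3-(hex-5-ynoyl)-1,3-oxazolidin-2-one, via mixed pivalic anhydride 7 (not isolated)
Conditions: t-BuCOCl, Et3N, THF, −20 °C; then 6, LiCl, −20 °C → rt
Reagents that add atoms: none
Why: N-Acylation of the oxazolidinone through the mixed pivalic anhydride (LiCl/Et3N variant) needs no strong base, so the terminal alkyne is untouched.

Step 4
Reactants: 8 N-hex-5-ynoyl oxazolidinone; 4 (Z)-1-bromo-3-iodobut-2-ene
Product: 10 (S)-4-benzyl-3-[(2R,4Z)-2-(but-3-yn-1-yl)-5-iodohex-4-enoyl]-1,3-oxazolidin-2-one, via sodium Z-enolate 9 (not isolated)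
Conditions: NaN(SiMe3)2, THF, −78 °C; then 4, −78 → −45 °C
Reagents that add atoms: none
Why: Evans asymmetric alkylation: the chelated sodium Z-enolate is attacked by the allylic bromide on the face opposite the benzyl group, which should set C1 as R and bring in the Z-C3=C4 unit, while the alkyne C–H is not deprotonated at −78 °C.

Step 5
Reactants: 10 alkylated imide
Product: 11 methyl (2R,4Z)-2-(but-3-yn-1-yl)-5-iodohex-4-enoate
Conditions: MeMgBr, MeOH, CH2Cl2, 0 °C
Reagents that add atoms: methoxymagnesium bromide (made in the flask from MeMgBr and MeOH), CO[Mg]Br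
Why: Magnesium methoxide transesterification cleaves the exocyclic acyl group selectively and mildly, so C1 should not epimerise and the auxiliary is recovered.

Step 6
Reactants: 11 methyl ester
Product: 13 (3R,5Z)-3-(but-3-yn-1-yl)-6-iodo-2-methylhept-5-en-2-ol, via methyl ketone 12 (not isolated)
Conditions: MeMgBr, CeCl3, THF, −78 → 0 °C
Reagents that add atoms: methylmagnesium bromide, C[Mg]Br
Why: Double addition of the methyl organocerium reagent to the ester gives the tertiary carbinol C15; its low basicity should suppress enolisation at C1 and the alkenyl iodide is inert to it.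

Step 7
Reactants: 13 tertiary alcohol
Product: 14 triethylsilyl ether of 13
Conditions: Et3SiOTf, 2,6-lutidine, CH2Cl2, −78 → 0 °C
Reagents that add atoms: triethylsilyl trifluoromethanesulfonate, CC[Si](CC)(CC)OS(=O)(=O)C(F)(F)F
Why: Silyl triflate silylation protects the hindered tertiary alcohol as a fluoride-labile ether ahead of the Lewis acidic and hydride steps.

Step 8
Reactants: 14 silyl ether alkyne
Product: 16 (2E,6R,8Z)-9-iodo-3-methyl-6-[2-(triethylsilyloxy)propan-2-yl]deca-2,8-dien-1-ol, via E-alkenyldimethylalane 15 (not isolated)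
Conditions: AlMe3, Cp2ZrCl2 (25 mol %), CH2Cl2, 0 °C → rt; then (CH2O)n, THF, 0 °C → rt
Reagents that add atoms: trimethylaluminium, C[Al](C)C; paraformaldehyde (as formaldehyde), C=O
Why: Negishi zirconium-catalysed carboalumination adds Me–Al syn across the terminal alkyne with aluminium on the terminal carbon, and hydroxymethylation of the alkenylalane with retention should give the E-trisubstituted allylic alcohol (C10–C12); the alkenyl iodide and silyl ether do not react with AlMe3.

Step 9
Reactants: 16 iodo allylic alcohol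
Product: 17 (2E,6R,8Z)-3,9-dimethyl-6-[2-(triethylsilyloxy)propan-2-yl]undeca-2,8,10-trien-1-ol
Conditions: CH2=CHSnBu3, Pd2(dba)3 (5 mol %), AsPh3 (20 mol %), NMP, rt → 50 °C
Reagents that add atoms: tributyl(vinyl)stannane, C=C[Sn](CCCC)(CCCC)CCCC
Why: Stille cross-coupling of the Z-alkenyl iodide under zerovalent palladium catalysis proceeds with retention of alkene geometry and gives the (Z)-2-methyl-1,3-diene end for the ring closure.

Step 10
Reactants: 17 dienyl allylic alcohol
Product: 18 (2E,6R,8Z)-3,9-dimethyl-6-[2-(triethylsilyloxy)propan-2-yl]undeca-2,8,10-trienal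
Conditions: MnO2, CH2Cl2, rt
Reagents that add atoms: none
Why: MnO2 oxidises only the primary allylic alcohol to the E-enal and leaves the diene and silyl ether alone.

Step 11
Reactants: 19 methyl 3-methylbut-2-enoate
Product: 21 tert-butyl[(1-methoxy-3-methylbuta-1,3-dien-1-yl)oxy]dimethylsilane, via lithium dienolate 20 (not isolated)
Conditions: LiN(i-Pr)2, THF, −78 °C; then t-BuMe2SiCl, DMPU, −78 °C → rt
Reagents that add atoms: tert-butylchlorodimethylsilane, CC(C)(C)[Si](C)(C)Cl
Why: γ-Deprotonation of the senecioate ester and O-silylation of the dienolate give the silyl dienol ether that serves as the C6–C9 nucleophile.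

Step 12
Reactants: 18 enal; 21 silyl dienol ether
Product: 23 methyl (2E,5R,6E,10R,12Z)-5-hydroxy-3,7,13-trimethyl-10-[2-(triethylsilyloxy)propan-2-yl]pentadeca-2,6,12,14-tetraenoate, via trichlorosilyl aldolate 22 (not isolated)
Conditions: SiCl4, binaphthyldiamine-derived chiral bisphosphoramide (5 mol %, antipode directing Re-face attack), i-Pr2NEt, CH2Cl2, −78 °C; aq. NaHCO3
Reagents that add atoms: none
Why: Lewis-base-activated SiCl4 vinylogous Mukaiyama aldol: the catalyst-bound trichlorosilyl cation activates the enal, the dienolate should react only at its γ-carbon to give the E-enoate, and Re-face attack sets C10 as R under catalyst control, the remote C1 centre having no influence.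

Step 13
Reactants: 23 hydroxy enoate
Product: 24 methyl (2E,5R,6E,10R,12Z)-3,7,13-trimethyl-5-(triethylsilyloxy)-10-[2-(triethylsilyloxy)propan-2-yl]pentadeca-2,6,12,14-tetraenoate
Conditions: Et3SiOTf, 2,6-lutidine, CH2Cl2, −78 °C
Reagents that add atoms: triethylsilyl trifluoromethanesulfonate, CC[Si](CC)(CC)OS(=O)(=O)C(F)(F)F
Why: Silylation of the secondary allylic alcohol keeps it from directing the titanium epoxidation in step 15 and from opening the oxirane later.

Step 14
Reactants: 24 bis-silyl enoate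
Product: 25 (2E,5R,6E,10R,12Z)-3,7,13-trimethyl-5-(triethylsilyloxy)-10-[2-(triethylsilyloxy)propan-2-yl]pentadeca-2,6,12,14-tetraen-1-ol
Conditions: i-Bu2AlH, CH2Cl2, −78 °C
Reagents that add atoms: none
Why: i-Bu2AlH reduces the conjugated ester in 1,2-fashion to the E-allylic alcohol needed for directed epoxidation, while the silyl ethers and the diene are inert.

Step 15
Reactants: 25 allylic alcohol
Product: 26 {(2R,3R)-3-[(2R,3E,7R,9Z)-4,10-dimethyl-2-(triethylsilyloxy)-7-[2-(triethylsilyloxy)propan-2-yl]dodeca-3,9,11-trien-1-yl]-3-methyloxiran-2-yl}methanol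
Conditions: Ti(Oi-Pr)4 (10 mol %), D-(−)-diethyl tartrate (12 mol %), t-BuOOH, 4 Å MS, CH2Cl2, −20 °C
Reagents that add atoms: tert-butyl hydroperoxide, CC(C)(C)OO
Why: Sharpless asymmetric epoxidation delivers oxygen only to the alkene of the primary allylic alcohol; D-(−)-tartrate should give the (7R,8R)-oxirane (the sense that takes geraniol to its 2R,3R epoxide), and the E geometry fixes C6 and C9 trans.

Step 16
Reactants: 26 epoxy alcohol
Product: 27 (2S,3R)-3-[(2R,3E,7R,9Z)-4,10-dimethyl-2-(triethylsilyloxy)-7-[2-(triethylsilyloxy)propan-2-yl]dodeca-3,9,11-trien-1-yl]-3-methyloxirane-2-carbaldehyde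
Conditions: Dess–Martin periodinane, NaHCO3, CH2Cl2, 0 °C → rt
Reagents that add atoms: none
Why: Buffered Dess–Martin oxidation gives the α,β-epoxy aldehyde without acid, so the oxirane and the configuration at C7 are kept (the descriptor changes only through priorities).

Step 17
Reactants: 27 epoxy aldehyde
Product: 28 (2R,3R)-2-ethenyl-3-methyl-3-[(2R,3E,7R,9Z)-4,10-dimethyl-2-(triethylsilyloxy)-7-[2-(triethylsilyloxy)propan-2-yl]dodeca-3,9,11-trien-1-yl]oxirane
Conditions: Ph3PCH3Br, KN(SiMe3)2, THF, 0 °C; then 27, −78 → 0 °C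
Reagents that add atoms: methyltriphenylphosphonium bromide, C[P+](c1ccccc1)(c1ccccc1)c1ccccc1.[Br-]
Why: Wittig methylenation of the epoxy aldehyde with the non-stabilised ylide at low temperature gives the vinyl oxirane, and C7 should not epimerise because the oxirane C–H is poorly acidic.

Step 18
Reactants: 28 bis-silyl vinyl oxirane
Product: 29 (2R,3E,7R,9Z)-1-[(2R,3R)-3-ethenyl-2-methyloxiran-2-yl]-7-(2-hydroxypropan-2-yl)-4,10-dimethyldodeca-3,9,11-trien-2-ol
Conditions: Bu4NF, THF, 0 °C → rt
Reagents that add atoms: none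
Why: Fluoride cleaves both triethylsilyl ethers under basic, acid-free conditions, under which the C10 hydroxyl should not open the vinyl oxirane.

Step 19
Reactants: 29 diol
Product: 30 (2R,3E,7R,9Z)-7-(2-acetoxypropan-2-yl)-1-[(2R,3R)-3-ethenyl-2-methyloxiran-2-yl]-4,10-dimethyldodeca-3,9,11-trien-2-yl acetate
Conditions: Ac2O, DMAP, Et3N, CH2Cl2, rt → 40 °C
Reagents that add atoms: acetic anhydride, CC(=O)OC(C)=O
Why: DMAP-catalysed (Steglich-type) acylation acetylates the secondary allylic alcohol quickly and the tertiary carbinol on warming, under basic conditions that the vinyl oxirane tolerates.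

Step 20
Reactants: 30 acyclic tetraene diacetate
Product: 31 (1R,3Z,5E,7R,8R,10R,11E)-7,8-epoxycembra-3,5,11-triene-10,15-diyl diacetate
Conditions: second-generation Grubbs catalyst RuCl2(=CHPh)(PCy3)(H2IMes) (10 mol %), toluene (0.5 mM), 80 °C
Reagents that add atoms: none
Why: The ruthenium alkylidene exchanges onto one of the two monosubstituted vinyl groups and then engages the other through [2+2] cycloaddition and cycloreversion of a ruthenacyclobutane, which expels ethene and forms the C5=C6 bond. The closest known reaction type is diene–ene ring-closing metathesis macrocyclisation onto the vinyl group of a (Z)-2-methyl-1,3-diene to give a macrocyclic Z,E-diene that is then saturated with diimide, well precedented for 16-membered macrolactones. The 14-membered carbocycle is closed head-to-head between the two terminal alkene carbons, with the new alkene inside the ring. No stereocentre is formed; the C5=C6 geometry (E expected) does not matter because step 21 saturates this bond, and C1, C7, C8 and C10 are not touched. The step needs site selectivity for the two vinyl groups over the trisubstituted C3=C4 and C11=C12 alkenes, which their methyl substituents secure, so no ring-contracted product should arise by attack at C3=C4. It also needs ring closure to beat oligomerisation, which high dilution and the two turn elements (Z-C3=C4 and the trans oxirane) should favour.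

Step 21
Reactants: 31 macrocyclic triene
Product: 32 (1R,3Z,7R,8R,10R,11E)-7,8-epoxycembra-3,11-diene-10,15-diyl diacetate (target)
Conditions: 2-nitrobenzenesulfonohydrazide, Et3N, CH2Cl2, rt
Reagents that add atoms: none
Why: Diimide generated in the flask transfers H2 in a concerted syn fashion to the least substituted alkene, so the disubstituted C5=C6 bond of the conjugated diene should be saturated while the trisubstituted C3=C4 and C11=C12 alkenes, the oxirane and the acetates remain.

**Compound list**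

1 | but-2-yn-1-ol | CC#CCO | starting material
2 | sodium cyclic (Z)-vinylalanate (2,2-bis(2-methoxyethoxy)-3-methyl-2,5-dihydro-1,2-oxaluminol-2-uide), not isolated | CC1=CCO[Al-]1(OCCOC)OCCOC.[Na+] | intermediate
3 | (Z)-3-iodobut-2-en-1-ol | C/C(I)=C/CO | intermediate
4 | (Z)-1-bromo-3-iodobut-2-ene | C/C(I)=C/CBr | intermediate
5 | hex-5-ynoic acid | C#CCCCC(=O)O | starting material
6 | (S)-4-benzyl-1,3-oxazolidin-2-one | O=C1N[C@@H](Cc2ccccc2)CO1 | starting material
7 | hex-5-ynoic pivalic anhydride, not isolated | C#CCCCC(=O)OC(=O)C(C)(C)C | intermediate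
8 | (S)-4-benzyl-3-(hex-5-ynoyl)-1,3-oxazolidin-2-one | C#CCCCC(=O)N1[C@@H](Cc2ccccc2)COC1=O | intermediate
9 | sodium (Z)-enolate of 8, not isolated | C#CCC/C=C(\[O-])N1[C@@H](Cc2ccccc2)COC1=O.[Na+] | intermediate
10 | (S)-4-benzyl-3-[(2R,4Z)-2-(but-3-yn-1-yl)-5-iodohex-4-enoyl]-1,3-oxazolidin-2-one | C#CCC[C@@H](C(=O)N1[C@@H](Cc2ccccc2)COC1=O)C/C=C(/C)I | intermediate
11 | methyl (2R,4Z)-2-(but-3-yn-1-yl)-5-iodohex-4-enoate | C#CCC[C@@H](C(=O)OC)C/C=C(/C)I | intermediate
12 | (3R,5Z)-3-(but-3-yn-1-yl)-6-iodohept-5-en-2-one, not isolated | C#CCC[C@@H](C(C)=O)C/C=C(/C)I | intermediate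
13 | (3R,5Z)-3-(but-3-yn-1-yl)-6-iodo-2-methylhept-5-en-2-ol | C#CCC[C@@H](C(C)(C)O)C/C=C(/C)I | intermediate
14 | {[(3R,5Z)-3-(but-3-yn-1-yl)-6-iodo-2-methylhept-5-en-2-yl]oxy}triethylsilane | C#CCC[C@@H](C(C)(C)O[Si](CC)(CC)CC)C/C=C(/C)I | intermediate
15 | dimethyl[(1E,5R,7Z)-8-iodo-2-methyl-5-[2-(triethylsilyloxy)propan-2-yl]nona-1,7-dien-1-yl]alane, not isolated | C[Al](C)/C=C(\C)CC[C@@H](C(C)(C)O[Si](CC)(CC)CC)C/C=C(/C)I | intermediate
16 | (2E,6R,8Z)-9-iodo-3-methyl-6-[2-(triethylsilyloxy)propan-2-yl]deca-2,8-dien-1-ol | OC/C=C(\C)CC[C@@H](C(C)(C)O[Si](CC)(CC)CC)C/C=C(/C)I | intermediate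
17 | (2E,6R,8Z)-3,9-dimethyl-6-[2-(triethylsilyloxy)propan-2-yl]undeca-2,8,10-trien-1-ol | OC/C=C(\C)CC[C@@H](C(C)(C)O[Si](CC)(CC)CC)C/C=C(/C)C=C | intermediate
18 | (2E,6R,8Z)-3,9-dimethyl-6-[2-(triethylsilyloxy)propan-2-yl]undeca-2,8,10-trienal | O=C/C=C(\C)CC[C@@H](C(C)(C)O[Si](CC)(CC)CC)C/C=C(/C)C=C | intermediate
19 | methyl 3-methylbut-2-enoate | CC(C)=CC(=O)OC | starting material
20 | lithium dienolate of 19, not isolated | C=C(C)C=C(OC)[O-].[Li+] | intermediate
21 | tert-butyl[(1-methoxy-3-methylbuta-1,3-dien-1-yl)oxy]dimethylsilane (ketene acetal geometry as formed) | C=C(C)C=C(OC)O[Si](C)(C)C(C)(C)C | intermediate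
22 | methyl (2E,5R,6E,10R,12Z)-3,7,13-trimethyl-5-(trichlorosilyloxy)-10-[2-(triethylsilyloxy)propan-2-yl]pentadeca-2,6,12,14-tetraenoate, not isolated | COC(=O)/C=C(\C)C[C@@H](O[Si](Cl)(Cl)Cl)/C=C(\C)CC[C@@H](C(C)(C)O[Si](CC)(CC)CC)C/C=C(/C)C=C | intermediate
23 | methyl (2E,5R,6E,10R,12Z)-5-hydroxy-3,7,13-trimethyl-10-[2-(triethylsilyloxy)propan-2-yl]pentadeca-2,6,12,14-tetraenoate | COC(=O)/C=C(\C)C[C@@H](O)/C=C(\C)CC[C@@H](C(C)(C)O[Si](CC)(CC)CC)C/C=C(/C)C=C | intermediate
24 | methyl (2E,5R,6E,10R,12Z)-3,7,13-trimethyl-5-(triethylsilyloxy)-10-[2-(triethylsilyloxy)propan-2-yl]pentadeca-2,6,12,14-tetraenoate | COC(=O)/C=C(\C)C[C@@H](O[Si](CC)(CC)CC)/C=C(\C)CC[C@@H](C(C)(C)O[Si](CC)(CC)CC)C/C=C(/C)C=C | intermediate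
25 | (2E,5R,6E,10R,12Z)-3,7,13-trimethyl-5-(triethylsilyloxy)-10-[2-(triethylsilyloxy)propan-2-yl]pentadeca-2,6,12,14-tetraen-1-ol | OC/C=C(\C)C[C@@H](O[Si](CC)(CC)CC)/C=C(\C)CC[C@@H](C(C)(C)O[Si](CC)(CC)CC)C/C=C(/C)C=C | intermediate
26 | {(2R,3R)-3-[(2R,3E,7R,9Z)-4,10-dimethyl-2-(triethylsilyloxy)-7-[2-(triethylsilyloxy)propan-2-yl]dodeca-3,9,11-trien-1-yl]-3-methyloxiran-2-yl}methanol | OC[C@H]1O[C@]1(C)C[C@@H](O[Si](CC)(CC)CC)/C=C(\C)CC[C@@H](C(C)(C)O[Si](CC)(CC)CC)C/C=C(/C)C=C | intermediate
27 | (2S,3R)-3-[(2R,3E,7R,9Z)-4,10-dimethyl-2-(triethylsilyloxy)-7-[2-(triethylsilyloxy)propan-2-yl]dodeca-3,9,11-trien-1-yl]-3-methyloxirane-2-carbaldehyde | O=C[C@H]1O[C@]1(C)C[C@@H](O[Si](CC)(CC)CC)/C=C(\C)CC[C@@H](C(C)(C)O[Si](CC)(CC)CC)C/C=C(/C)C=C | intermediate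
28 | (2R,3R)-2-ethenyl-3-methyl-3-[(2R,3E,7R,9Z)-4,10-dimethyl-2-(triethylsilyloxy)-7-[2-(triethylsilyloxy)propan-2-yl]dodeca-3,9,11-trien-1-yl]oxirane | C=C[C@H]1O[C@]1(C)C[C@@H](O[Si](CC)(CC)CC)/C=C(\C)CC[C@@H](C(C)(C)O[Si](CC)(CC)CC)C/C=C(/C)C=C | intermediate
29 | (2R,3E,7R,9Z)-1-[(2R,3R)-3-ethenyl-2-methyloxiran-2-yl]-7-(2-hydroxypropan-2-yl)-4,10-dimethyldodeca-3,9,11-trien-2-ol | C=C[C@H]1O[C@]1(C)C[C@@H](O)/C=C(\C)CC[C@@H](C(C)(C)O)C/C=C(/C)C=C | intermediate
30 | (2R,3E,7R,9Z)-7-(2-acetoxypropan-2-yl)-1-[(2R,3R)-3-ethenyl-2-methyloxiran-2-yl]-4,10-dimethyldodeca-3,9,11-trien-2-yl acetate | C=C[C@H]1O[C@]1(C)C[C@@H](OC(C)=O)/C=C(\C)CC[C@@H](C(C)(C)OC(C)=O)C/C=C(/C)C=C | intermediate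
31 | (1R,3Z,5E,7R,8R,10R,11E)-7,8-epoxycembra-3,5,11-triene-10,15-diyl diacetate | CC(=O)O[C@H]1/C=C(\C)CC[C@@H](C(C)(C)OC(C)=O)C/C=C(/C)\C=C\[C@H]2O[C@]2(C)C1 | intermediate
32 | (1R,3Z,7R,8R,10R,11E)-7,8-epoxycembra-3,11-diene-10,15-diyl diacetate (CNP0282098.2) | CC(=O)O[C@H]1/C=C(\C)CC[C@@H](C(C)(C)OC(C)=O)C/C=C(/C)CC[C@H]2O[C@]2(C)C1 | target

**Step count and risks**

Total step count: 21. Longest linear sequence: 19 steps (steps 1, 2, 4–10 and 12–21, from but-2-yn-1-ol); 18 steps from hex-5-ynoic acid.

Steps most likely to fail: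

Step 20 (ring-closing metathesis). Ring closure may lose to intermolecular metathesis, or the catalyst may load unproductively on the diene as a stabilised vinylalkylidene while the branched, oxygen-bearing vinyl oxirane initiates too slowly. The fallback is a relay ring-closing metathesis that sets out from epoxy aldehyde 27. Wittig olefination with the ylide from (hex-5-en-1-yl)triphenylphosphonium bromide and KN(SiMe3)2 should give the (Z)-hepta-1,6-dienyl oxirane bis(triethylsilyl) ether F1. Bu4NF should then give the relay diol F2, and Ac2O/DMAP/Et3N the relay diacetate F3. With the same ruthenium catalyst the metal loads on the unhindered terminal alkene of the tether, expels cyclopentene and is thereby placed as the alkylidene on C6. This alkylidene then closes onto the vinyl group of the diene, and the route is rejoined at 31.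

Step 12 (asymmetric vinylogous aldol). Facial selectivity may be poor, or conversion low, because the β,β-disubstituted enal is a weak electrophile. The fallback replaces catalyst-controlled C–C bond formation by reagent-controlled reduction and sets out from 23 as obtained, whatever its ratio of C10 epimers. Dess–Martin oxidation should give the dienone methyl (2E,6E,10R,12Z)-3,7,13-trimethyl-5-oxo-10-[2-(triethylsilyloxy)propan-2-yl]pentadeca-2,6,12,14-tetraenoate F4. Corey–Bakshi–Shibata reduction with the (S)-2-methyl-oxazaborolidine and catecholborane at −78 °C, in which the alkenyl group acts as the large substituent, should then return 23 with the 10R configuration.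

Step 8 (carboalumination and hydroxymethylation). The alkenylalane may react only sluggishly with paraformaldehyde without ate-complex activation (an alkyllithium cannot be used beside the alkenyl iodide), so protodealumination on work-up would erode the yield. The fallback is acylative trapping and sets out from 14. The same alane 15 is quenched with methyl chloroformate, which needs no activation, to give the E-enoate methyl (2E,6R,8Z)-9-iodo-3-methyl-6-[2-(triethylsilyloxy)propan-2-yl]deca-2,8-dienoate F5. Reduction with i-Bu2AlH at −78 °C then rejoins the route at 16.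

**Further compounds**

F1 | step 20 | (2R,3R)-2-[(1Z)-hepta-1,6-dien-1-yl]-3-methyl-3-[(2R,3E,7R,9Z)-4,10-dimethyl-2-(triethylsilyloxy)-7-[2-(triethylsilyloxy)propan-2-yl]dodeca-3,9,11-trien-1-yl]oxirane | C=CCCC/C=C\[C@H]1O[C@]1(C)C[C@@H](O[Si](CC)(CC)CC)/C=C(\C)CC[C@@H](C(C)(C)O[Si](CC)(CC)CC)C/C=C(/C)C=C
F2 | step 20 | (2R,3E,7R,9Z)-1-[(2R,3R)-3-[(1Z)-hepta-1,6-dien-1-yl]-2-methyloxiran-2-yl]-7-(2-hydroxypropan-2-yl)-4,10-dimethyldodeca-3,9,11-trien-2-ol | C=CCCC/C=C\[C@H]1O[C@]1(C)C[C@@H](O)/C=C(\C)CC[C@@H](C(C)(C)O)C/C=C(/C)C=C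
F3 | step 20 | (2R,3E,7R,9Z)-7-(2-acetoxypropan-2-yl)-1-[(2R,3R)-3-[(1Z)-hepta-1,6-dien-1-yl]-2-methyloxiran-2-yl]-4,10-dimethyldodeca-3,9,11-trien-2-yl acetate | C=CCCC/C=C\[C@H]1O[C@]1(C)C[C@@H](OC(C)=O)/C=C(\C)CC[C@@H](C(C)(C)OC(C)=O)C/C=C(/C)C=C
F4 | step 12 | methyl (2E,6E,10R,12Z)-3,7,13-trimethyl-5-oxo-10-[2-(triethylsilyloxy)propan-2-yl]pentadeca-2,6,12,14-tetraenoate | COC(=O)/C=C(\C)CC(=O)/C=C(\C)CC[C@@H](C(C)(C)O[Si](CC)(CC)CC)C/C=C(/C)C=C
F5 | step 8 | methyl (2E,6R,8Z)-9-iodo-3-methyl-6-[2-(triethylsilyloxy)propan-2-yl]deca-2,8-dienoate | COC(=O)/C=C(\C)CC[C@@H](C(C)(C)O[Si](CC)(CC)CC)C/C=C(/C)I
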